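**Strategy.** Everything rests on cutting the carbocycle of the tetrahydronaphtho[2,3-b]furan half at both of its aryl–C(sp3) bonds, C4a–C5 and C8a–C8 (primed locants: dihydrobenzofuran half). The key step generates an aryne at C4a/C8a, next to the C9 ether oxygen, and traps it with an (E,E)-pentadienyl group on C2′: one intramolecular [4+2] closes the cyclohexadiene ring and, through the O–C3′–C2′ tether, the pyran ring, and sets C5 and C8. The feature exploited is the cis-5,8-disubstituted six-membered ring annulated on adjacent arene carbons peri to that oxygen. The precursor is a cis-2′-dienyl-3′-aryloxy-3′-methyl-dihydrobenzofuran whose aryl group is a 5-bromo-6-iodobenzofuran, assembled from a benzofuranone.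

Key step: step 16

Assumption: the target is the (5S,8R,2′R,3′R) isomer; unprimed locants follow naphtho[2,3-b]furan numbering (O1, C2, C3, C3a, C4, C4a, C5–C8, C8a, C9, C9a), primed locants the 2,3-dihydro-1-benzofuran unit, and the halves are joined by the C8–C2′ bond and the C9–O–C3′ ether.

**Ring A building block**

Step 1
Reactants: 1 2-bromo-3-methylphenol
Product: 2 3-bromo-2-hydroxy-4-methylbenzaldehyde
Conditions: (CH2O)n, MgCl2, Et3N, MeCN, reflux
Reagents that add atoms: paraformaldehyde (formaldehyde), C=O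
Why: Casnati–Skattebøl ortho-formylation: the magnesium phenoxide delivers formaldehyde to the only free ortho carbon and a second formaldehyde takes up the hydride, so the para position stays untouched; no stereocentre.

Step 2
Reactants: 2 3-bromo-2-hydroxy-4-methylbenzaldehyde
Product: 3 3-bromo-2-(methoxymethoxy)-4-methylbenzaldehyde
Conditions: MOMCl, i-Pr2NEt, CH2Cl2, 0 °C to rt
Reagents that add atoms: chloromethyl methyl ether, COCCl
Why: Williamson-type O-alkylation of the phenol gives an acetal ether that should survive the later base, hydride, ylide and organolithium steps.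

Step 3
Reactants: 3 3-bromo-2-(methoxymethoxy)-4-methylbenzaldehyde
Product: 5 3-bromo-2-(methoxymethoxy)-4-methylphenol, via aryl formate 4 (not isolated)
Conditions: mCPBA, CH2Cl2, 0 °C to rt; then K2CO3, MeOH, rt
Reagents that add atoms: mCPBA, OOC(=O)c1cccc(Cl)c1
Why: Baeyer–Villiger (Dakin-type) oxidation: the electron-rich aryl group migrates in the peroxy-hemiacetal, and methanolysis of the formate frees only the new phenol, which differentiates the two catechol oxygens.

Step 4
Reactants: 5 3-bromo-2-(methoxymethoxy)-4-methylphenol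
Product: 7 (3RS)-6-bromo-3-hydroxy-7-(methoxymethoxy)-5-methyl-1-benzofuran-2(3H)-one, via hydroxy acid 6 (not isolated)
Conditions: glyoxylic acid (aq), NaOH, H2O, rt; HCl to pH 2, extraction; then DCC, CH2Cl2, 0 °C
Reagents that add atoms: glyoxylic acid, OC(=O)C=O
Why: Ortho-hydroxyalkylation of the phenoxide by glyoxylate (para is blocked by methyl, the other ortho position by the ether) followed by carbodiimide lactonisation gives the mandelic lactone; its stereocentre is racemic and is flattened in step 11.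

**Ring B building block**

Step 5
Reactants: 8 2-methoxy-5-methylphenol
Product: 9 4-bromo-2-methoxy-5-methylphenol
Conditions: NBS, MeCN, 0 °C
Reagents that add atoms: N-bromosuccinimide, O=C1CCC(=O)N1Br
Why: Electrophilic aromatic bromination goes para to the free hydroxyl, the strongest director, at the carbon that later becomes one aryne carbon.

Step 6
Reactants: 9 4-bromo-2-methoxy-5-methylphenol
Product: 10 1-(4-bromo-2-methoxy-5-methylphenoxy)propan-2-one
Conditions: chloroacetone, K2CO3, KI (cat.), acetone, reflux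
Reagents that add atoms: chloroacetone, CC(=O)CCl
Why: Williamson etherification of the phenoxide with the α-chloro ketone.

Step 7
Reactants: 10 1-(4-bromo-2-methoxy-5-methylphenoxy)propan-2-one
Product: 11 5-bromo-7-methoxy-3,4-dimethyl-1-benzofuran
Conditions: polyphosphoric acid, 80 °C
Reagents that add atoms: none
Why: Acid-mediated cyclodehydration (intramolecular Friedel–Crafts hydroxyalkylation, then loss of water) can only close on the single free ortho carbon and gives the 3,4-dimethylbenzofuran.

Step 8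
Reactants: 11 5-bromo-7-methoxy-3,4-dimethyl-1-benzofuran
Product: 12 5-bromo-3,4-dimethyl-1-benzofuran-7-ol
Conditions: BBr3, CH2Cl2, −78 °C to 0 °C
Reagents that add atoms: none
Why: Lewis acid demethylation of the aryl methyl ether through its bromoborane complex; benzofuran and aryl bromide should be inert.

Step 9
Reactants: 12 5-bromo-3,4-dimethyl-1-benzofuran-7-ol
Product: 13 5-bromo-6-iodo-3,4-dimethyl-1-benzofuran-7-ol
Conditions: I2, NaHCO3, THF/H2O, 0 °C to rt
Reagents that add atoms: iodine, II
Why: Electrophilic iodination of the phenoxide at its only free ortho carbon (para is methyl-blocked) installs the halogen that later triggers aryne formation; the furan C-2 is far less nucleophilic than the phenoxide ring.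

**Union and elaboration**

Step 10
Reactants: 7 (3RS)-6-bromo-3-hydroxy-7-(methoxymethoxy)-5-methyl-1-benzofuran-2(3H)-one; 13 5-bromo-6-iodo-3,4-dimethyl-1-benzofuran-7-ol
Product: 14 (3RS)-6-bromo-3-[(5-bromo-6-iodo-3,4-dimethyl-1-benzofuran-7-yl)oxy]-7-(methoxymethoxy)-5-methyl-1-benzofuran-2(3H)-one
Conditions: PPh3, DIAD, THF, 0 °C to rt
Reagents that add atoms: none
Why: Mitsunobu etherification: the acidic, hindered phenol displaces the activated secondary benzylic α-carbonyl hydroxyl by SN2, forging the crowded aryl ether at a still secondary carbon; configuration is irrelevant because step 11 passes through the enolate.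

Step 11
Reactants: 14 (3RS)-6-bromo-3-[(5-bromo-6-iodo-3,4-dimethyl-1-benzofuran-7-yl)oxy]-7-(methoxymethoxy)-5-methyl-1-benzofuran-2(3H)-one
Product: 15 (3R)-6-bromo-3-[(5-bromo-6-iodo-3,4-dimethyl-1-benzofuran-7-yl)oxy]-7-(methoxymethoxy)-3,5-dimethyl-1-benzofuran-2(3H)-one
Conditions: MeI, Cs2CO3 (solid), O-allyl-N-(9-anthracenylmethyl)cinchonidinium or -cinchoninium bromide (10 mol%, whichever series gives 3R), toluene, −40 °C
Reagents that add atoms: iodomethane, CI
Why: Asymmetric phase-transfer C-methylation of the aromatic 2-oxidobenzofuran enolate: the chiral ammonium ion pair shields one enolate face and sets C-3 as R (of the two pseudo-enantiomeric salts, the one giving R is taken), and both enantiomers of 14 converge on the same planar enolate.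

Step 12
Reactants: 15 (3R)-6-bromo-3-[(5-bromo-6-iodo-3,4-dimethyl-1-benzofuran-7-yl)oxy]-7-(methoxymethoxy)-3,5-dimethyl-1-benzofuran-2(3H)-one
Product: 16 (3R)-6-bromo-3-[(5-bromo-6-iodo-3,4-dimethyl-1-benzofuran-7-yl)oxy]-7-(methoxymethoxy)-3,5-dimethyl-2,3-dihydro-1-benzofuran-2-ol (both C-2 epimers)
Conditions: i-Bu2AlH, CH2Cl2, −78 °C
Reagents that add atoms: none
Why: Partial reduction of the aryl lactone to the lactol: the tetrahedral aluminium alkoxide is stable at −78 °C and collapses only on work-up; C-3 is untouched and C-2 forms as an inconsequential epimer mixture.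

Step 13
Reactants: 17 (2E)-5-bromopent-2-ene
Product: 18 [(3E)-pent-3-en-1-yl]triphenylphosphonium bromide
Conditions: PPh3, MeCN, reflux
Reagents that add atoms: triphenylphosphine, c1ccc(cc1)P(c1ccccc1)c1ccccc1
Why: SN2 quaternisation of the phosphine by the primary homoallylic bromide; the E-alkene is not involved.

Step 14
Reactants: 16 (3R)-6-bromo-3-[(5-bromo-6-iodo-3,4-dimethyl-1-benzofuran-7-yl)oxy]-7-(methoxymethoxy)-3,5-dimethyl-2,3-dihydro-1-benzofuran-2-ol; 18 [(3E)-pent-3-en-1-yl]triphenylphosphonium bromide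
Product: 19 3-bromo-6-[(2S,3Z,6E)-2-[(5-bromo-6-iodo-3,4-dimethyl-1-benzofuran-7-yl)oxy]octa-3,6-dien-2-yl]-2-(methoxymethoxy)-4-methylphenol
Conditions: KN(SiMe3)2, THF, −78 °C to rt (ylide in excess)
Reagents that add atoms: none
Why: Wittig olefination of the hydroxy-aldehyde form of the lactol with a non-stabilised ylide under salt-free conditions should give the Z-alkene; the quaternary centre cannot epimerise (its descriptor changes to S only through the priority rules).

Step 15
Reactants: 19 3-bromo-6-[(2S,3Z,6E)-2-[(5-bromo-6-iodo-3,4-dimethyl-1-benzofuran-7-yl)oxy]octa-3,6-dien-2-yl]-2-(methoxymethoxy)-4-methylphenol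
Product: 22 (2R,3R)-6-bromo-3-[(5-bromo-6-iodo-3,4-dimethyl-1-benzofuran-7-yl)oxy]-7-(methoxymethoxy)-3,5-dimethyl-2-[(1E,3E)-penta-1,3-dien-1-yl]-2,3-dihydro-1-benzofuran, via selenide 20 (not isolated), via selenoxide 21 (not isolated)
Conditions: PhSeCl, K2CO3, CH2Cl2, −78 °C; then H2O2 (30%), pyridine, 0 °C to rt
Reagents that add atoms: none
Why: Phenylselenoetherification closes the dihydrofuran by 5-exo-trig anti addition across the Z-alkene, and selenoxide syn-elimination, which avoids the oxygen-bearing carbon, moves the double bond into conjugation as the E isomer; C-2 is set in the cyclisation by allylic 1,3-strain, the C3–OAr bond (smaller than methyl) eclipsing the Z-alkene while the arene stands perpendicular, so the side chain should end cis to the aryloxy group.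

Step 16
Reactants: 22 (2R,3R)-6-bromo-3-[(5-bromo-6-iodo-3,4-dimethyl-1-benzofuran-7-yl)oxy]-7-(methoxymethoxy)-3,5-dimethyl-2-[(1E,3E)-penta-1,3-dien-1-yl]-2,3-dihydro-1-benzofuran
Product: 25 (5S,8R,2′R,3′R)-6′-bromo-7′-(methoxymethoxy)-3,4,5,3′,5′-pentamethyl-5,8-dihydro cycloadduct (C8–C2′ bond; C9–O–C3′ ether), via aryl-lithium 23 (not isolated), via aryne 24 (not isolated)
Conditions: n-BuLi (1.05 equiv), THF, −95 °C to rt, 0.005 M
Reagents that add atoms: none
Why: Iodine–lithium exchange at C-6 of the benzofuran (much faster than bromine–lithium exchange at the hindered ring A bromide) gives 2-bromoaryl-lithium 23, which loses LiBr on warming to the 5,6-benzofuranyne 24, and this is trapped within the molecule by the (E,E)-diene in a concerted suprafacial [4+2] cycloaddition. The closest known reaction type is the intramolecular aryne Diels–Alder reaction of arynes that carry a dienyl chain on an ortho oxygen substituent. The cyclohexadiene ring closes by the [4+2] itself (C8a–C8 and C4a–C5 in one event), and the pyran ring is the six-membered ring spanned by the O–C3′–C2′ tether between C-9 and the inner diene terminus. C-5 follows from the E,E geometry, which puts the C-5 and C-8 hydrogens cis; C-8 is controlled by C-2′, because the tether is expected to react through the half-chair in which the C2′–O bond lies near the diene plane (inside position), the C-3′ aryl is pseudo-equatorial and the C-3′ methyl rather than the aryl ring is 1,3-diaxial to the inside hydrogen of C-8, which gives the 8,2′-cis hydrogens. The step needs this facial selectivity, exchange at iodine only, and cycloaddition faster than capture of the aryne by butyl- or aryl-lithium; the rigid cis-fused dihydrobenzofuran, the iodide, and high dilution with one equivalent of n-BuLi are meant to secure them.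

Step 17
Reactants: 25 (5S,8R,2′R,3′R)-6′-bromo-7′-(methoxymethoxy)-3,4,5,3′,5′-pentamethyl-5,8-dihydro cycloadduct
Product: 26 (5S,8R,2′R,3′R)-6′-bromo-7′-(methoxymethoxy)-3,4,5,3′,5′-pentamethyl-5,6,7,8-tetrahydro pentacycle
Conditions: 2-nitrobenzenesulfonohydrazide, Et3N, CH2Cl2, rt, under argon
Reagents that add atoms: none
Why: Diimide generated in the flask transfers H2 in a concerted syn fashion to the cis-disubstituted ring alkene only; aryl bromide, benzofuran and benzylic ethers should be inert and no stereocentre is touched.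

Step 18
Reactants: 17 (2E)-5-bromopent-2-ene
Product: 27 [(3E)-pent-3-en-1-yl]zinc bromide (THF solution, used directly)
Conditions: Zn dust (activated), LiCl, THF, 40 °C
Reagents that add atoms: zinc, [Zn]
Why: Direct oxidative insertion of LiCl-activated zinc into the primary C–Br bond gives a homoallylic organozinc that keeps the E geometry.

Step 19
Reactants: 26 (5S,8R,2′R,3′R)-6′-bromo-7′-(methoxymethoxy)-3,4,5,3′,5′-pentamethyl-5,6,7,8-tetrahydro pentacycle; 27 [(3E)-pent-3-en-1-yl]zinc bromide
Product: 28 (5S,8R,2′R,3′R)-7′-(methoxymethoxy)-3,4,5,3′,5′-pentamethyl-6′-[(3E)-pent-3-en-1-yl]-5,6,7,8-tetrahydro pentacycle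
Conditions: Pd(OAc)2 (2 mol%), SPhos (4 mol%), THF, 50 °C
Reagents that add atoms: none
Why: Negishi cross-coupling of the primary alkylzinc reagent with the hindered aryl bromide; the biaryl dicyclohexylphosphine should make reductive elimination outrun β-hydride elimination, and the alkene geometry is untouched.

Step 20
Reactants: 28 (5S,8R,2′R,3′R)-7′-(methoxymethoxy)-3,4,5,3′,5′-pentamethyl-6′-[(3E)-pent-3-en-1-yl]-5,6,7,8-tetrahydro pentacycle
Product: 29 target, (5S,8R,2′R,3′R)-3,4,5,3′,5′-pentamethyl-6′-[(3E)-pent-3-en-1-yl]-5,6,7,8-tetrahydro pentacycle-7′-ol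
Conditions: ZnBr2, n-PrSH, CH2Cl2, 0 °C, short reaction time
Reagents that add atoms: none
Why: Lewis acid-assisted acetal exchange: ZnBr2 activates the methoxymethyl acetal and the thiol carries off the CH2OMe group, which should free the phenol fast enough to spare the tertiary benzylic ether and the alkene; no stereocentre is affected.

**Compound list**

1 | 2-bromo-3-methylphenol | Cc1cccc(O)c1Br | starting material
2 | 3-bromo-2-hydroxy-4-methylbenzaldehyde | Cc1ccc(C=O)c(O)c1Br | intermediate
3 | 3-bromo-2-(methoxymethoxy)-4-methylbenzaldehyde | COCOc1c(C=O)ccc(C)c1Br | intermediate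
4 | 3-bromo-2-(methoxymethoxy)-4-methylphenyl formate | COCOc1c(OC=O)ccc(C)c1Br | intermediate
5 | 3-bromo-2-(methoxymethoxy)-4-methylphenol | COCOc1c(O)ccc(C)c1Br | intermediate
6 | (RS)-2-[4-bromo-2-hydroxy-3-(methoxymethoxy)-5-methylphenyl]-2-hydroxyacetic acid | COCOc1c(O)c(cc(C)c1Br)C(O)C(O)=O | intermediate
7 | (3RS)-6-bromo-3-hydroxy-7-(methoxymethoxy)-5-methyl-1-benzofuran-2(3H)-one | COCOc1c2OC(=O)C(O)c2cc(C)c1Br | intermediate
8 | 2-methoxy-5-methylphenol | COc1ccc(C)cc1O | starting material
9 | 4-bromo-2-methoxy-5-methylphenol | COc1cc(Br)c(C)cc1O | intermediate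
10 | 1-(4-bromo-2-methoxy-5-methylphenoxy)propan-2-one | COc1cc(Br)c(C)cc1OCC(C)=O | intermediate
11 | 5-bromo-7-methoxy-3,4-dimethyl-1-benzofuran | COc1cc(Br)c(C)c2c(C)coc12 | intermediate
12 | 5-bromo-3,4-dimethyl-1-benzofuran-7-ol | Cc1coc2c(O)cc(Br)c(C)c12 | intermediate
13 | 5-bromo-6-iodo-3,4-dimethyl-1-benzofuran-7-ol | Cc1coc2c(O)c(I)c(Br)c(C)c12 | intermediate
14 | (3RS)-6-bromo-3-[(5-bromo-6-iodo-3,4-dimethyl-1-benzofuran-7-yl)oxy]-7-(methoxymethoxy)-5-methyl-1-benzofuran-2(3H)-one | COCOc1c2OC(=O)C(Oc3c(I)c(Br)c(C)c4c(C)coc34)c2cc(C)c1Br | intermediate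
15 | (3R)-6-bromo-3-[(5-bromo-6-iodo-3,4-dimethyl-1-benzofuran-7-yl)oxy]-7-(methoxymethoxy)-3,5-dimethyl-1-benzofuran-2(3H)-one | COCOc1c2OC(=O)[C@](C)(Oc3c(I)c(Br)c(C)c4c(C)coc34)c2cc(C)c1Br | intermediate
16 | (3R)-6-bromo-3-[(5-bromo-6-iodo-3,4-dimethyl-1-benzofuran-7-yl)oxy]-7-(methoxymethoxy)-3,5-dimethyl-2,3-dihydro-1-benzofuran-2-ol (C-2 epimers) | COCOc1c2OC(O)[C@](C)(Oc3c(I)c(Br)c(C)c4c(C)coc34)c2cc(C)c1Br | intermediate
17 | (2E)-5-bromopent-2-ene | C/C=C/CCBr | starting material
18 | [(3E)-pent-3-en-1-yl]triphenylphosphonium bromide | C/C=C/CC[P+](c1ccccc1)(c1ccccc1)c1ccccc1.[Br-] | intermediate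
19 | 3-bromo-6-[(2S,3Z,6E)-2-[(5-bromo-6-iodo-3,4-dimethyl-1-benzofuran-7-yl)oxy]octa-3,6-dien-2-yl]-2-(methoxymethoxy)-4-methylphenol | COCOc1c(O)c(cc(C)c1Br)[C@@](C)(Oc1c(I)c(Br)c(C)c2c(C)coc12)/C=C\C/C=C/C | intermediate
20 | (2S,3R)-6-bromo-3-[(5-bromo-6-iodo-3,4-dimethyl-1-benzofuran-7-yl)oxy]-7-(methoxymethoxy)-3,5-dimethyl-2-[(1S,3E)-1-(phenylselanyl)pent-3-en-1-yl]-2,3-dihydro-1-benzofuran | COCOc1c2O[C@H]([C@@H]([Se]c3ccccc3)C/C=C/C)[C@](C)(Oc3c(I)c(Br)c(C)c4c(C)coc34)c2cc(C)c1Br | intermediate
21 | Se-oxide of 20 (selenoxide, both configurations at selenium) | COCOc1c2O[C@H]([C@@H]([Se](=O)c3ccccc3)C/C=C/C)[C@](C)(Oc3c(I)c(Br)c(C)c4c(C)coc34)c2cc(C)c1Br | intermediate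
22 | (2R,3R)-6-bromo-3-[(5-bromo-6-iodo-3,4-dimethyl-1-benzofuran-7-yl)oxy]-7-(methoxymethoxy)-3,5-dimethyl-2-[(1E,3E)-penta-1,3-dien-1-yl]-2,3-dihydro-1-benzofuran | COCOc1c2O[C@H](/C=C/C=C/C)[C@](C)(Oc3c(I)c(Br)c(C)c4c(C)coc34)c2cc(C)c1Br | intermediate
23 | 6-lithio analogue of 22 (lithium in place of iodine on the benzofuran) | COCOc1c2O[C@H](/C=C/C=C/C)[C@](C)(Oc3c([Li])c(Br)c(C)c4c(C)coc34)c2cc(C)c1Br | intermediate
24 | 5,6-didehydrobenzofuran (aryne) from 23 | COCOc1c2O[C@H](/C=C/C=C/C)[C@](C)(OC3=C4OC=C(C)C4=C(C)C#C3)c2cc(C)c1Br | intermediate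
25 | (5S,8R,2′R,3′R)-cycloadduct: 3,4,5-trimethyl-5,8-dihydronaphtho[2,3-b]furan joined by C8–C2′ and C9–O–C3′ to 6′-bromo-7′-(methoxymethoxy)-3′,5′-dimethyl-2′,3′-dihydro-1-benzofuran | Brc1c(C)cc2c(c1OCOC)O[C@@H]1[C@@H]3C=C[C@H](C)c4c3c(c3occ(C)c3c4C)O[C@]21C | intermediate
26 | (5S,8R,2′R,3′R)-5,6,7,8-tetrahydro analogue of 25 | Brc1c(C)cc2c(c1OCOC)O[C@@H]1[C@@H]3CC[C@H](C)c4c3c(c3occ(C)c3c4C)O[C@]21C | intermediate
27 | [(3E)-pent-3-en-1-yl]zinc bromide | C/C=C/CC[Zn]Br | intermediate
28 | (5S,8R,2′R,3′R)-7′-O-methoxymethyl ether of the target | C/C=C/CCc1c(C)cc2c(c1OCOC)O[C@@H]1[C@@H]3CC[C@H](C)c4c3c(c3occ(C)c3c4C)O[C@]21C | intermediate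
29 | target, (5S,8R,2′R,3′R): 3,4,5-trimethyl-5,6,7,8-tetrahydronaphtho[2,3-b]furan joined by C8–C2′ and C9–O–C3′ to 3′,5′-dimethyl-6′-[(3E)-pent-3-en-1-yl]-2′,3′-dihydro-1-benzofuran-7′-ol | C/C=C/CCc1c(C)cc2c(c1O)O[C@@H]1[C@@H]3CC[C@H](C)c4c3c(c3occ(C)c3c4C)O[C@]21C | target

**Totals.** Total step count: 20. Longest linear sequence: 14 steps (5–9, 10–12, 14–17, 19, 20), starting from 2-methoxy-5-methylphenol 8; the ring A branch (steps 1–4) is one step shorter.

**Steps most likely to fail**

Step 16 (key step). The diene may add to the wrong face of the aryne, or the aryl-lithium and aryne may be diverted by bromine–lithium exchange on ring A or by butyl addition. Fallback, from 16 back to 25: the dihydrofuran is left open during the cycloaddition and C-2′ becomes a temporary, freely chosen stereocentre. Lactol 16 is opened by the alkenylzinc reagent made from (E)-pent-3-en-1-yne, Cp2Zr(H)Cl and Me2Zn, and the (3R)-epimer of the resulting dienyl carbinol F1 is silylated on both oxygens (t-BuMe2SiOSO2CF3, 2,6-lutidine) to bis-silyl ether F2. Treatment with n-BuLi as in step 16 should give cycloadduct F3, in which a bulky silyloxy group instead of a ring oxygen biases the tether; the 3-epimer is equally accessible and is used if it steers the diene better. n-Bu4NF then frees diol F4, Parikh–Doering oxidation (SO3·pyridine, DMSO, i-Pr2NEt) of the secondary alcohol gives ketone F5, and the neighbouring phenol closes it to hemiketal F6. Reduction of the derived oxocarbenium ion (Et3SiH, BF3·OEt2, −78 °C) should deliver 25, because only the cis-fused dihydrofuran is accessible; C-2′ then follows from C-3′ and the temporary centre is erased.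

Step 15. The selenium electrophile may close the six-membered ring instead (6-endo), attack the remote alkene, or give poor selectivity at C-2. Fallback, from 16 back to 22: the alkenylzinc addition described above is used to obtain the (3S)-epimer of the dienyl carbinol F7, separated from its epimer by chromatography. Mitsunobu cyclodehydration (PPh3, DIAD, THF) lets the phenol displace the activated dienylic hydroxyl with inversion and should give 22, with C-2 fixed by the carbinol configuration instead of by the conformation of the alkene.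

Step 11. The ion-pair-controlled methylation may give low enantiomeric excess. Fallback, from 14 back to 16: methylation with an achiral phase-transfer salt (n-Bu4NBr, K2CO3, MeI) gives racemic lactone F8. Ring opening with sodium (1R,2S,5R)-mentholate gives two diastereomeric menthyl esters, from which the (2R)-configured menthyl ester F9 is separated by chromatography or crystallisation. Reduction with i-Bu2AlH at −78 °C takes the ester to the aldehyde, which closes to lactol 16.

**Further compounds**

F1 | step 16 | 3-bromo-6-[(2R,3R,4E,6E)-2-[(5-bromo-6-iodo-3,4-dimethyl-1-benzofuran-7-yl)oxy]-3-hydroxyocta-4,6-dien-2-yl]-2-(methoxymethoxy)-4-methylphenol | COCOc1c(O)c(cc(C)c1Br)[C@@](C)(Oc1c(I)c(Br)c(C)c2c(C)coc12)[C@H](O)/C=C/C=C/C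
F2 | step 16 | bis(tert-butyldimethylsilyl) ether of F1 (phenol and carbinol oxygens) | COCOc1c(O[Si](C)(C)C(C)(C)C)c(cc(C)c1Br)[C@@](C)(Oc1c(I)c(Br)c(C)c2c(C)coc12)[C@H](O[Si](C)(C)C(C)(C)C)/C=C/C=C/C
F3 | step 16 | cycloadduct of F2: (5S,8R,2′R,3′R)-5,8-dihydro tetracycle with C2′–OSi, open dihydrofuran and aryl silyl ether | COCOc1c(O[Si](C)(C)C(C)(C)C)c(cc(C)c1Br)[C@@]2(C)Oc3c4occ(C)c4c(C)c4c3[C@H]([C@H]2O[Si](C)(C)C(C)(C)C)C=C[C@@H]4C
F4 | step 16 | diol from F3 (free phenol and C2′ carbinol) | COCOc1c(O)c(cc(C)c1Br)[C@@]2(C)Oc3c4occ(C)c4c(C)c4c3[C@H]([C@H]2O)C=C[C@@H]4C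
F5 | step 16 | C2′ ketone from F4 | COCOc1c(O)c(cc(C)c1Br)[C@@]2(C)Oc3c4occ(C)c4c(C)c4c3[C@H](C2=O)C=C[C@@H]4C
F6 | step 16 | cyclic hemiketal of F5 (2′-hydroxy analogue of 25) | Brc1c(C)cc2c(c1OCOC)O[C@]1(O)[C@@H]3C=C[C@H](C)c4c3c(c3occ(C)c3c4C)O[C@]21C
F7 | step 15 | 3-bromo-6-[(2R,3S,4E,6E)-2-[(5-bromo-6-iodo-3,4-dimethyl-1-benzofuran-7-yl)oxy]-3-hydroxyocta-4,6-dien-2-yl]-2-(methoxymethoxy)-4-methylphenol | COCOc1c(O)c(cc(C)c1Br)[C@@](C)(Oc1c(I)c(Br)c(C)c2c(C)coc12)[C@@H](O)/C=C/C=C/C
F8 | step 11 | racemic 6-bromo-3-[(5-bromo-6-iodo-3,4-dimethyl-1-benzofuran-7-yl)oxy]-7-(methoxymethoxy)-3,5-dimethyl-1-benzofuran-2(3H)-one | COCOc1c2OC(=O)C(C)(Oc3c(I)c(Br)c(C)c4c(C)coc34)c2cc(C)c1Br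
F9 | step 11 | (1R,2S,5R)-menthyl (2R)-2-[4-bromo-2-hydroxy-3-(methoxymethoxy)-5-methylphenyl]-2-[(5-bromo-6-iodo-3,4-dimethyl-1-benzofuran-7-yl)oxy]propanoate | COCOc1c(O)c(cc(C)c1Br)[C@@](C)(Oc1c(I)c(Br)c(C)c2c(C)coc12)C(=O)O[C@@H]1C[C@H](C)CC[C@H]1C(C)C
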